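Cedar levels off early.

| flask | X | Z | G | remark | time |
|---|---|---|---|---|---|
| cedar | 40 mM | 44 mM | 22 µM | the very flask that is asked about, followed so far |  |
| maple | 20 mM | 44 mM | 22 µM | run made earlier |  |
| flask | 40 mM | 44.0 mM | 22 µM |  | 30 h |

| run | time / h | X / % | J / % |
|---|---|---|---|
| cedar | 0.500 | 76.5 | 26.3 |
| cedar | 1.50 | 67.6 | 32.3 |
| cedar | 3.00 | 65.5 | 34.5 |
| cedar | 4.00 | 66.8 | 32.9 |
| cedar | 6.00 | 64.0 | 35.1 |
| maple | 1.00 | 65.6 | 33.7 |
| maple | 3.00 | 62.1 | 38.7 |
| maple | 6.00 | 60.0 | 38.2 |
| maple | 8.00 | 60.7 | 39.0 |
| maple | 12.0 | 60.8 | 39.0 |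

(each reading ± 1 percentage point)

- part of the X gone at 30 h
- the J standing at 30 h, as a percentage of the X charged

- for J the Q are counted in
- reactions considered so far: X + Z + G <-> J + G; G + J <-> Q; Z + G -> E

Follow one X: while G works it passes to J and back, and its odds of standing as J go with the Z left. So we carry the standing odds, which maple's last reading puts at 0.777: the fraction of X that is J, over the fraction of X left times the fraction of Z left, a mass-action quotient for this Z charge. Cedar's last reading, with the same Z and twice the X of maple, reads 0.794. Such agreement looks like an equilibrium, so we hold maple's odds for cedar at 30 h, which gives 34.7% of the X gone and standing as J.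

The forecast says 35% gone (33.5% to 36.5%) and 35% as J (33.5% to 36.5%), holding that “Losing G therefore no longer matters”. Cedar gives 35.0% gone and 35.0% as J.

    X + Z + G ⇌ J + G, rate k1*[X]*[Z]*[G] forward; the back reaction follows from the equilibrium constant (K = 18.2 /M, k = 1.06 × 10⁶ /M²/h)
    G + J ⇌ Q (K = 1280 /M, k = 24.2 /M/h)
    Z + G → E (k = 11.0 /M/h)

In cedar, the forward rate of X + Z into J alone, the way back not counted and the other concentrations as charged, gives X a half-life of 0.68 h, short against the 30 h asked, and half of this step's turnover up to that time is done by 0.261 h. At 30.0 h, cedar's G is down to 0.917% of the catalyst charged and this step's relaxation half-life, both ways together, stands at 29.2 h.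

In the neighbour flask with 100 mM of X on the same Z, the odds of 0.777 give 25.1% as J. That flask gives 25.3%, with 43% of its Z left.

Readings and results are simulated for substances that don't exist; scatter was added.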